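## Retrosynthetic overview

1. Target ⇒ spiro enone carrying a C3 ketone: the (Z)-bromomethylidene comes from 1,1-dibromo-olefination, then removal of the less hindered bromine.
2. Spiro enone ⇒ spiro cyclohexadienone with two identical arms on C6: the C7 hydroxyl directs hydrogenation to the syn arm and so fixes C6.
3. Dienone ⇒ saturated spiro bromohydrin ketone ⇒ one-flask bicyclisation of an acyclic α-methylene ketone with 2-(trimethylsilyloxy)butadiene: Diels–Alder (ring B, quaternary C6), then enantioselective bromo-Prins closure (ring A, C7 and C9).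
4. Acyclic enone ⇒ mesityl oxide + allyltrimethylsilane + a formaldehyde iminium salt (Sakurai / Mannich / elimination).
5. Ring order: B first, A second, both in the same operation; no protecting groups.

Assumption: atoms are numbered C1–C5 (ring B), C6 (spiro), C7–C11 (ring A), C15 = exocyclic carbon; the oxazaborolidine is used as the enantiomer that leaves the Si face of the bound C7 ketone open.

## Route

Step 1
Reactants: 1 4-methylpent-3-en-2-one (mesityl oxide); 2 allyltrimethylsilane
Product: 6 4,4-dimethyl-3-methylidenehept-6-en-2-one, via trichlorotitanium enolate 3 (not isolated), via Mannich base 4 (not isolated), via methiodide 5 (not isolated)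
Conditions: TiCl4, CH2Cl2, −78 °C; then CH2=NMe2+ I−, −78 → 0 °C; aq NaHCO3; crude 4: MeI, Et2O, 23 °C; then aq NaHCO3/CH2Cl2, 23 °C
Reagents that add atoms: N,N-dimethylmethylideneammonium iodide (CH2=NMe2+ I−), C=[N+](C)C.[I-]
Why: Hosomi–Sakurai conjugate allylation builds the CMe2 quaternary carbon and gives the titanium enolate regiospecifically at C6, which is trapped by the iminium ion (Mannich reaction) and, after N-methylation, loses trimethylamine by E1cB elimination to give the α-methylene ketone; no stereocentre remains.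

Step 2
Reactants: 6 4,4-dimethyl-3-methylidenehept-6-en-2-one; 7 2-(trimethylsilyloxy)buta-1,3-diene
Product: 10 (7S,9R)-9-bromo-7-hydroxy-7,11,11-trimethylspiro[5.5]undecan-3-one, via silyl enol ether adduct 8 (not isolated), via bromo silyl enol ether 9 (not isolated)
Conditions: 7 (1.5 equiv), chiral 1-(2-methylphenyl)-3,3-diphenyltetrahydro-1H,3H-pyrrolo[1,2-c][1,3,2]oxazaborole (C24H24BNO)·AlBr3 (1.2 equiv, enantiomer chosen for the 7S,9R configuration of 10), CH2Cl2, −78 → −20 °C; then 1 M HCl, THF, 0 °C
Reagents that add atoms: aluminium tribromide, Br[Al](Br)Br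
Why: Proposed new method: the boron Lewis acid first promotes the Diels–Alder reaction (Mukaiyama–Michael/Michael in the stepwise limit, first bond at the unhindered methylene) that forms ring B and the quaternary C6, then binds the more basic saturated acetyl group so that the tethered terminal alkene adds to its Si face through a chair with the C7 methyl equatorial (avoiding a syn-diaxial clash with the axial C11 methyl), and the C9 cation is quenched by bromide from the aluminate on the equatorial face, trans to oxygen (7S,9R); the closest known reactions are Lewis-acid Diels–Alder additions of 2-siloxydienes to α-substituted enones, halo-Prins cyclisations of olefinic carbonyl compounds with titanium or aluminium halides, and oxazaborolidinium-promoted enantioselective additions to methyl ketones.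

Step 3
Reactants: 10 (7S,9R)-9-bromo-7-hydroxy-7,11,11-trimethylspiro[5.5]undecan-3-one
Product: 11 (7S,9R)-9-bromo-7-hydroxy-7,11,11-trimethylspiro[5.5]undeca-1,4-dien-3-one
Conditions: 2-iodoxybenzoic acid (IBX, 3 equiv), 4-methoxypyridine N-oxide (3 equiv), DMSO, 25 °C
Reagents that add atoms: none
Why: IBX dehydrogenation of the ketone at both α,β-positions gives the cross-conjugated dienone, in which C6 carries two identical arms, under non-basic conditions that leave the tertiary alcohol and secondary bromide (C7, C9) untouched and avoid retro-aldol aromatisation.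

Step 4
Reactants: 11 (7S,9R)-9-bromo-7-hydroxy-7,11,11-trimethylspiro[5.5]undeca-1,4-dien-3-one
Product: 12 (6S,7S,9R)-9-bromo-7-hydroxy-7,11,11-trimethylspiro[5.5]undec-4-en-3-one
Conditions: H2 (1 atm), [Ir(cod)(PCy3)(py)]PF6 (10 mol %), CH2Cl2, 0 → 23 °C
Reagents that add atoms: none
Why: Hydroxyl-directed homogeneous hydrogenation: the axial C7–OH binds iridium and reaches only the enone alkene on the equatorial (gauche, syn) arm of C6, not the anti-periplanar axial arm, so saturation of the syn arm alone makes C6 a stereocentre with the 6S configuration.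

Step 5
Reactants: 12 (6S,7S,9R)-9-bromo-7-hydroxy-7,11,11-trimethylspiro[5.5]undec-4-en-3-one
Product: 13 (6S,7S,9R)-9-bromo-3-(dibromomethylidene)-7,11,11-trimethylspiro[5.5]undec-4-en-7-ol
Conditions: CBr4 (2 equiv), P(Oi-Pr)3 (4 equiv), CH2Cl2, 0 → 23 °C
Reagents that add atoms: carbon tetrabromide, BrC(Br)(Br)Br
Why: Ramirez-type dibromo-olefination (Wittig-type reaction of the dibromomethylene phosphorus ylide formed in situ) at the only ketone; the hindered tertiary alcohol does not react and no stereocentre is touched.

Step 6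
Reactants: 13 (6S,7S,9R)-9-bromo-3-(dibromomethylidene)-7,11,11-trimethylspiro[5.5]undec-4-en-7-ol
Product: 14 (3Z,6S,7S,9R)-9-bromo-3-(bromomethylidene)-7,11,11-trimethylspiro[5.5]undec-4-en-7-ol
Conditions: Bu3SnH (1.05 equiv), Pd(PPh3)4 (5 mol %), 2,6-di-tert-butyl-4-methylphenol (cat.), PhMe, 23 °C, dark
Reagents that add atoms: none
Why: Stereoselective hydrogenolysis of a 1,1-dibromoalkene: zerovalent palladium inserts into the less hindered C–Br bond, the one syn to the sp3 C2 methylene (the in-plane C4–H buttresses the other bromine), and tin hydride replaces it by hydrogen with retention, leaving the bromine syn to C4 (3Z) while the secondary alkyl bromide is inert without a radical chain.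

## Compound list

1 | 4-methylpent-3-en-2-one (mesityl oxide) | CC(=O)C=C(C)C | starting material
2 | allyltrimethylsilane | C=CC[Si](C)(C)C | starting material
3 | trichlorotitanium enolate of 4,4-dimethylhept-6-en-2-one (O–TiCl3 on C2, C2=C3 enolate) | CC(O[Ti](Cl)(Cl)Cl)=CC(C)(C)CC=C | intermediate
4 | 3-[(dimethylamino)methyl]-4,4-dimethylhept-6-en-2-one (racemic) | CC(=O)C(CN(C)C)C(C)(C)CC=C | intermediate
5 | (2-acetyl-3,3-dimethylhex-5-en-1-yl)trimethylammonium iodide (racemic) | CC(=O)C(C[N+](C)(C)C)C(C)(C)CC=C.[I-] | intermediate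
6 | 4,4-dimethyl-3-methylidenehept-6-en-2-one | CC(=O)C(=C)C(C)(C)CC=C | intermediate
7 | 2-(trimethylsilyloxy)buta-1,3-diene | C=CC(=C)O[Si](C)(C)C | starting material
8 | 1-[1-(2-methylpent-4-en-2-yl)-4-(trimethylsilyloxy)cyclohex-3-en-1-yl]ethan-1-one (configuration at the ring quaternary carbon not controlled) | CC(=O)C1(CCC(O[Si](C)(C)C)=CC1)C(C)(C)CC=C | intermediate
9 | (7S,9R)-9-bromo-7,11,11-trimethyl-3-(trimethylsilyloxy)spiro[5.5]undec-3-en-7-ol (both C6 epimers; O7 bound to boron until work-up) | CC1(C)C[C@@H](Br)C[C@](C)(O)C12CCC(O[Si](C)(C)C)=CC2 | intermediate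
10 | (7S,9R)-9-bromo-7-hydroxy-7,11,11-trimethylspiro[5.5]undecan-3-one | CC1(C)C[C@@H](Br)C[C@](C)(O)C12CCC(=O)CC2 | intermediate
11 | (7S,9R)-9-bromo-7-hydroxy-7,11,11-trimethylspiro[5.5]undeca-1,4-dien-3-one | CC1(C)C[C@@H](Br)C[C@](C)(O)C12C=CC(=O)C=C2 | intermediate
12 | (6S,7S,9R)-9-bromo-7-hydroxy-7,11,11-trimethylspiro[5.5]undec-4-en-3-one | CC1(C)C[C@@H](Br)C[C@](C)(O)[C@@]12C=CC(=O)CC2 | intermediate
13 | (6S,7S,9R)-9-bromo-3-(dibromomethylidene)-7,11,11-trimethylspiro[5.5]undec-4-en-7-ol | CC1(C)C[C@@H](Br)C[C@](C)(O)[C@@]12C=CC(=C(Br)Br)CC2 | intermediate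
14 | (3Z,6S,7S,9R)-9-bromo-3-(bromomethylidene)-7,11,11-trimethylspiro[5.5]undec-4-en-7-ol | CC1(C)C[C@@H](Br)C[C@](C)(O)[C@@]12C=C/C(=C\Br)CC2 | target

## Step count and risks

Total step count: 6. Longest linear sequence: 6 steps (1 → 6 → 10 → 11 → 12 → 13 → 14).

Three steps most likely to fail:

Step 2. The hindered acetyl group may resist Prins closure, and the enantioselectivity of this closure is unproven. The fallback sets out again from 1, builds the rings one at a time and fixes C7 by a catalytic allylboration, and comes back at 10. Deconjugative double alkylation of 1 with 2,2-bis(2-bromoethyl)-1,3-dioxolane (KOt-Bu, t-BuOH/THF) gives 1-[8-(prop-1-en-2-yl)-1,4-dioxaspiro[4.5]decan-8-yl]ethan-1-one F1. Enantioselective allylboration of its methyl ketone (allylB(pin), chiral aminophenol-derived boron catalyst, NaOt-Bu, MeOH, PhMe) gives (2S)-2-[8-(prop-1-en-2-yl)-1,4-dioxaspiro[4.5]decan-8-yl]pent-4-en-2-ol F2. Acetylation (Ac2O, Sc(OTf)3, MeCN) gives (2S)-2-[8-(prop-1-en-2-yl)-1,4-dioxaspiro[4.5]decan-8-yl]pent-4-en-2-yl acetate F3, the ester suppressing retro-Prins fragmentation. HBr in AcOH/CH2Cl2 at −20 °C protonates the isopropenyl group; the tertiary cation is captured by the allyl terminus in a chair, bromide adds equatorially, and the ketal is hydrolysed on aqueous work-up, giving (7S,9R)-9-bromo-7,11,11-trimethyl-3-oxospiro[5.5]undecan-7-yl acetate F4. K2CO3 in MeOH then returns 10.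

Step 4. The iridium catalyst may over-reduce, or may bind the hindered tertiary alcohol poorly. The fallback sets out from 11 and comes back at 12. It replaces substrate direction by reagent control: copper hydride made from Cu(OAc)2 (5 mol %), the matched enantiomer of DTBM-SEGPHOS, polymethylhydrosiloxane and t-BuOH in PhMe at 0 °C reduces one of the two diastereotopic enone arms in a 1,4-sense and protonates the enolate in situ. This fallback makes no new compound (F0).

Step 6. The two C–Br bonds of 13 may not be differentiated well enough. The fallback sets out from 12 and comes back at 14. A Wittig reaction of 12 with bromomethylidenetriphenylphosphorane (from Ph3P+CH2Br Br− and KN(SiMe3)2, THF, −78 → 0 °C) gives 14 together with (3E,6S,7S,9R)-9-bromo-3-(bromomethylidene)-7,11,11-trimethylspiro[5.5]undec-4-en-7-ol F5. The isomers are separated on silica, and the unwanted isomer is re-equilibrated by sensitised irradiation and recycled.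

Further compounds

F1 | step 2 | 1-[8-(prop-1-en-2-yl)-1,4-dioxaspiro[4.5]decan-8-yl]ethan-1-one | CC(=O)C1(CCC2(CC1)OCCO2)C(C)=C
F2 | step 2 | (2S)-2-[8-(prop-1-en-2-yl)-1,4-dioxaspiro[4.5]decan-8-yl]pent-4-en-2-ol | C=CC[C@](C)(O)C1(CCC2(CC1)OCCO2)C(C)=C
F3 | step 2 | (2S)-2-[8-(prop-1-en-2-yl)-1,4-dioxaspiro[4.5]decan-8-yl]pent-4-en-2-yl acetate | C=CC[C@](C)(OC(C)=O)C1(CCC2(CC1)OCCO2)C(C)=C
F4 | step 2 | (7S,9R)-9-bromo-7,11,11-trimethyl-3-oxospiro[5.5]undecan-7-yl acetate | CC1(C)C[C@@H](Br)C[C@](C)(OC(C)=O)C12CCC(=O)CC2
F0 | step 4 | none | none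
F5 | step 6 | (3E,6S,7S,9R)-9-bromo-3-(bromomethylidene)-7,11,11-trimethylspiro[5.5]undec-4-en-7-ol | CC1(C)C[C@@H](Br)C[C@](C)(O)[C@@]12C=C/C(=C/Br)CC2
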